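Assumption: the SMILES is taken as drawn (an ent-labdane, 6-OH trans to the C10 methyl); positions are cited with labdane numbering (ring carbons C1–C10, C17 = formyl carbon on C8, side chain C11–C16).

**Retrosynthetic overview**
1. Target ⇒ C6–O bond by visible-light singlet-oxygen γ-oxygenation of the silyl dienol ether of enal 14 ⇒ 14 from the C17 methyl of 13 (SeO2).
2. 13 ⇒ C12–C13 B-alkyl Suzuki union of 9-vinyl decalin 8 with the (Z)-β-iodo enoate 11, which carries the side-chain geometry.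
3. 8 ⇒ enone 5 by vinyl Grignard addition and Pd/formate allylic hydrogenolysis (C9–H delivered anti to the C10 methyl).
4. 5 ⇒ doubly alkylated (S)-carvone 3 by reductive Heck closure of the C3–C4 bond (gem-dimethyl carbon), then alkene hydrogenation.
5. Ring order: ring B is the carvone ring (C5 bought, C10 set by anti alkylation); ring A is closed in step 3.

**Route**

Step 1
Reactants: 1 (S)-(+)-carvone
Product: 2 (5S,6R)-2,6-dimethyl-5-(prop-1-en-2-yl)cyclohex-2-en-1-one
Conditions: LDA, THF, −78 °C; MeI, −78 → 0 °C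
Reagents that add atoms: iodomethane, CI
Why: Kinetic α′-enolate alkylation of carvone; the new C6 centre (trans major) is irrelevant because it is re-enolised in step 2.

Step 2
Reactants: 2 (5S,6R)-2,6-dimethyl-5-(prop-1-en-2-yl)cyclohex-2-en-1-one
Product: 3 (5R,6R)-6-[(2Z)-3-chloroprop-2-en-1-yl]-2,6-dimethyl-5-(prop-1-en-2-yl)cyclohex-2-en-1-one
Conditions: LDA, THF, −78 °C; (Z)-ClCH2CH=CHCl, DMPU, n-Bu4NI (cat.), −78 → 23 °C
Reagents that add atoms: (Z)-1,3-dichloropropene, Cl/C=C\CCl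
Why: Diastereoselective enolate alkylation in which the allylic chloride enters anti to the C5 isopropenyl group, setting the quaternary C10 with methyl cis to isopropenyl (the later trans ring fusion).

Step 3
Reactants: 3 (5R,6R)-6-[(2Z)-3-chloroprop-2-en-1-yl]-2,6-dimethyl-5-(prop-1-en-2-yl)cyclohex-2-en-1-one
Product: 4 (4aR,8aR)-2,5,5,8a-tetramethyl-4a,5,8,8a-tetrahydronaphthalen-1(4H)-one
Conditions: Pd(OAc)2 (5 mol %), P(t-Bu)3·HBF4 (10 mol %), HCO2Na, n-Bu4NCl, DMF, 90 °C
Reagents that add atoms: none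
Why: Intramolecular reductive Heck reaction: the (Z)-alkenyl-Pd adds 6-exo-trig to the internal carbon of the isopropenyl group and the neopentyl Pd (no β-H) is reduced by formate to CH3, giving ring A with the gem-dimethyl carbon and no new stereocentre.

Step 4
Reactants: 4 (4aR,8aR)-2,5,5,8a-tetramethyl-4a,5,8,8a-tetrahydronaphthalen-1(4H)-one
Product: 5 (4aR,8aR)-2,5,5,8a-tetramethyl-4a,5,6,7,8,8a-hexahydronaphthalen-1(4H)-one
Conditions: H2 (1 atm), RhCl(PPh3)3 (5 mol %), benzene–EtOH, 23 °C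
Reagents that add atoms: none
Why: Wilkinson hydrogenation reduces the cis-disubstituted ring-A alkene and leaves the trisubstituted enone alkene untouched (the selectivity known from carvone to carvotanacetone).

Step 5
Reactants: 5 (4aR,8aR)-2,5,5,8a-tetramethyl-4a,5,6,7,8,8a-hexahydronaphthalen-1(4H)-one
Product: 8 (1R,4aR,8aR)-1-ethenyl-2,5,5,8a-tetramethyl-1,4,4a,5,6,7,8,8a-octahydronaphthalene, via bromomagnesium alkoxide 6 (not isolated), via tertiary allylic formate 7 (not isolated)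
Conditions: CH2=CHMgBr, THF, 0 → 23 °C; HCO2Ac, 0 °C; then Pd(OAc)2 (5 mol %), n-Bu3P (10 mol %), 50 °C
Reagents that add atoms: vinylmagnesium bromide, C=C[Mg]Br
Why: Grignard 1,2-addition followed by Tsuji Pd/formate allylic hydrogenolysis: the formate-derived Pd–H delivers hydride to the more substituted allyl terminus (C9) from the Pd-bearing face anti to the C10 methyl, giving the skipped diene with C9–H trans to the angular methyl.

Step 6
Reactants: 9 methyl 4-hydroxybut-2-ynoate
Product: 11 methyl (2Z)-4-(acetyloxy)-3-iodobut-2-enoate, via hydroxy vinyl iodide 10 (not isolated)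
Conditions: NaI, AcOH, 70 °C; then Ac2O, DMAP (cat.), 23 °C
Reagents that add atoms: sodium iodide, [Na+].[I-]; acetic anhydride, CC(=O)OC(C)=O
Why: Conjugate addition of iodide to the ynoate with anti protonation gives the (Z)-β-iodo enoate (I cis to CO2Me), and the primary alcohol is acetylated in the same pot.

Step 7
Reactants: 8 (1R,4aR,8aR)-1-ethenyl-2,5,5,8a-tetramethyl-1,4,4a,5,6,7,8,8a-octahydronaphthalene; 11 methyl (2Z)-4-(acetyloxy)-3-iodobut-2-enoate
Product: 13 methyl (2E)-3-[(acetyloxy)methyl]-5-[(1R,4aR,8aR)-2,5,5,8a-tetramethyl-1,4,4a,5,6,7,8,8a-octahydronaphthalen-1-yl]pent-2-enoate, via B-alkyl-9-BBN borane 12 (not isolated)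
Conditions: 9-BBN, THF, 23 °C; then 11, Pd(dppf)Cl2 (5 mol %), K3PO4 (3 M aq.), DMF, 23 °C
Reagents that add atoms: none
Why: 9-BBN hydroborates only the monosubstituted vinyl group (anti-Markovnikov) and the B-alkyl Suzuki–Miyaura coupling forms C12–C13 with retention of the iodide geometry, so the ester ends cis to the chain.

Step 8
Reactants: 13 methyl (2E)-3-[(acetyloxy)methyl]-5-[(1R,4aR,8aR)-2,5,5,8a-tetramethyl-1,4,4a,5,6,7,8,8a-octahydronaphthalen-1-yl]pent-2-enoate
Product: 14 methyl (2E)-3-[(acetyloxy)methyl]-5-[(1S,4aR,8aR)-2-formyl-5,5,8a-trimethyl-1,4,4a,5,6,7,8,8a-octahydronaphthalen-1-yl]pent-2-enoate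
Conditions: SeO2, 1,4-dioxane, 80 °C
Reagents that add atoms: selenium dioxide, O=[Se]=O
Why: Riley allylic oxidation (ene then [2,3] shift) acts at the more substituted end of the electron-rich ring alkene, where CH3 is preferred over the hindered C9 methine; the electron-poor enoate is inert.

Step 9
Reactants: 14 methyl (2E)-3-[(acetyloxy)methyl]-5-[(1S,4aR,8aR)-2-formyl-5,5,8a-trimethyl-1,4,4a,5,6,7,8,8a-octahydronaphthalen-1-yl]pent-2-enoate
Product: 17 methyl (2E)-3-[(acetyloxy)methyl]-5-[(1S,4R,4aR,8aS)-2-formyl-4-hydroxy-5,5,8a-trimethyl-1,4,4a,5,6,7,8,8a-octahydronaphthalen-1-yl]pent-2-enoate, via silyl dienol ether 15 (not isolated), via allylic hydroperoxide 16 (not isolated)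
Conditions: TBSOTf, Et3N, CH2Cl2, −78 → 0 °C; pentane filtration and solvent switch; O2, TPP (1 mol %), white LEDs, CH2Cl2–MeOH, −40 °C; then PPh3, −40 → 23 °C
Reagents that add atoms: dioxygen, O=O
Why: Proposed new method: singlet-oxygen γ-oxygenation of a locked s-trans, enal-derived silyl dienol ether; [4+2] is geometrically impossible and the α-carbon C8 is fully substituted, so 1O2 attacks the diene terminus C6 via a perepoxide/zwitterion stabilised as the O-silyl oxocarbenium, methanol removes the silyl group and protonates the peroxide, and PPh3 reduces OOH to OH; attack anti to the C10 methyl and the axial C4 methyl sets C6 with OH trans to the angular methyl; closest known reaction type: photo-oxygenation/autoxidation of steroidal 3,5-dienol ethers to 6-hydroperoxy-4-en-3-ones and the silatropic ene reaction of silyl enol ethers with 1O2.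

**Compound list**
1 | (S)-(+)-carvone, (5S)-2-methyl-5-(prop-1-en-2-yl)cyclohex-2-en-1-one | O=C1C(C)=CC[C@H](C(C)=C)C1 | starting material
2 | (5S,6R)-2,6-dimethyl-5-(prop-1-en-2-yl)cyclohex-2-en-1-one (trans-6-methylcarvone; the minor C6 epimer converges in step 2) | O=C1C(C)=CC[C@H](C(C)=C)[C@H]1C | intermediate
3 | (5R,6R)-6-[(2Z)-3-chloroprop-2-en-1-yl]-2,6-dimethyl-5-(prop-1-en-2-yl)cyclohex-2-en-1-one (chloroallyl trans to isopropenyl) | O=C1C(C)=CC[C@H](C(C)=C)[C@@]1(C)C/C=C\Cl | intermediate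
4 | (4aR,8aR)-2,5,5,8a-tetramethyl-4a,5,8,8a-tetrahydronaphthalen-1(4H)-one (trans-fused, ring-A alkene C2=C3) | O=C1C(C)=CC[C@@H]2C(C)(C)C=CC[C@@]12C | intermediate
5 | (4aR,8aR)-2,5,5,8a-tetramethyl-4a,5,6,7,8,8a-hexahydronaphthalen-1(4H)-one | O=C1C(C)=CC[C@@H]2C(C)(C)CCC[C@@]12C | intermediate
6 | bromomagnesium (1R,4aR,8aR)-1-ethenyl-2,5,5,8a-tetramethyl-1,4,4a,5,6,7,8,8a-octahydronaphthalen-1-olate (vinyl anti to the angular methyl) | C=C[C@@]1(O[Mg]Br)C(C)=CC[C@@H]2C(C)(C)CCC[C@@]12C | intermediate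
7 | (1R,4aR,8aR)-1-ethenyl-2,5,5,8a-tetramethyl-1,4,4a,5,6,7,8,8a-octahydronaphthalen-1-yl formate | C=C[C@@]1(OC=O)C(C)=CC[C@@H]2C(C)(C)CCC[C@@]12C | intermediate
8 | (1R,4aR,8aR)-1-ethenyl-2,5,5,8a-tetramethyl-1,4,4a,5,6,7,8,8a-octahydronaphthalene (C9–H trans to the angular methyl) | C=C[C@@H]1C(C)=CC[C@@H]2C(C)(C)CCC[C@@]12C | intermediate
9 | methyl 4-hydroxybut-2-ynoate | COC(=O)C#CCO | starting material
10 | methyl (2Z)-4-hydroxy-3-iodobut-2-enoate | COC(=O)/C=C(\I)CO | intermediate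
11 | methyl (2Z)-4-(acetyloxy)-3-iodobut-2-enoate | COC(=O)/C=C(\I)COC(C)=O | intermediate
12 | 9-{2-[(1R,4aR,8aR)-2,5,5,8a-tetramethyl-1,4,4a,5,6,7,8,8a-octahydronaphthalen-1-yl]ethyl}-9-borabicyclo[3.3.1]nonane | C(C[C@@H]1C(C)=CC[C@@H]2C(C)(C)CCC[C@@]12C)B1C2CCCC1CCC2 | intermediate
13 | methyl (2E)-3-[(acetyloxy)methyl]-5-[(1R,4aR,8aR)-2,5,5,8a-tetramethyl-1,4,4a,5,6,7,8,8a-octahydronaphthalen-1-yl]pent-2-enoate | COC(=O)/C=C(\CC[C@@H]1C(C)=CC[C@@H]2C(C)(C)CCC[C@@]12C)COC(C)=O | intermediate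
14 | methyl (2E)-3-[(acetyloxy)methyl]-5-[(1S,4aR,8aR)-2-formyl-5,5,8a-trimethyl-1,4,4a,5,6,7,8,8a-octahydronaphthalen-1-yl]pent-2-enoate | COC(=O)/C=C(\CC[C@@H]1C(C=O)=CC[C@@H]2C(C)(C)CCC[C@@]12C)COC(C)=O | intermediate
15 | O-TBS dienol ether of 14 (C17=C8 enol ether, drawn Z as expected from the s-trans enal; C6=C7 alkene) | COC(=O)/C=C(\CC[C@@H]1/C(=C\O[Si](C)(C)C(C)(C)C)C=C[C@@H]2C(C)(C)CCC[C@@]12C)COC(C)=O | intermediate
16 | C6 hydroperoxide of 14, methyl (2E)-3-[(acetyloxy)methyl]-5-[(1S,4R,4aR,8aS)-2-formyl-4-hydroperoxy-5,5,8a-trimethyl-1,4,4a,5,6,7,8,8a-octahydronaphthalen-1-yl]pent-2-enoate | COC(=O)/C=C(\CC[C@@H]1C(C=O)=C[C@@H](OO)[C@@H]2C(C)(C)CCC[C@@]12C)COC(C)=O | intermediate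
17 | methyl (2E)-3-[(acetyloxy)methyl]-5-[(1S,4R,4aR,8aS)-2-formyl-4-hydroxy-5,5,8a-trimethyl-1,4,4a,5,6,7,8,8a-octahydronaphthalen-1-yl]pent-2-enoate (CNP0112124.1) | COC(=O)/C=C(\CC[C@@H]1C(C=O)=C[C@@H](O)[C@@H]2C(C)(C)CCC[C@@]12C)COC(C)=O | target

**Step count and risks**
Total step count: 9. Longest linear sequence: 8 (steps 1–5 and 7–9; step 6 makes the coupling partner).

Three steps most likely to fail:

Step 9 (the proposed new photo-oxygenation). The risks are [2+2] attack of 1O2 on the enol-ether bond (dioxetane cleavage to the C8 ketone) and base-induced dehydration of hydroperoxide 16. The fallback is a known vinylogous Rubottom oxidation. It sets out from 14, which is silylated as in step 9, but 15 is now isolated. Dimethyldioxirane in acetone at −78 °C epoxidises the distal C6=C7 bond from the face anti to the angular methyl, giving the epoxy silyl enol ether F7. Buffered aqueous work-up opens F7 with loss of the silyl group, and the route is rejoined at 17.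

Step 8 (SeO2 oxidation). The risks are competing oxidation at the C9 methine, a stop at the allylic alcohol, or over-oxidation. The fallback sets out from 13 and moves the oxygen in through an epoxide. mCPBA epoxidises the ring alkene from the face anti to the angular methyl to give the epoxide F4. Cp2TiCl (Cp2TiCl2, Mn, THF) isomerises it to the exocyclic allylic alcohol F5. SOCl2 converts F5 with allylic transposition (SNi′) into the primary allylic chloride F6. N-Methylmorpholine N-oxide with catalytic NaI in MeCN oxidises F6 to the enal, and the route is rejoined at 14.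

Step 5 (vinyl addition and Pd/formate hydrogenolysis). The risks are hydride delivery to an allyl terminus other than C9 (conjugated dienes) and β-hydride elimination to trienes. The fallback sets out from 5 and builds the C9 centre by hydroboration. Wittig methylenation (Ph3P=CH2, toluene, 90 °C) gives the exocyclic diene F1. 9-BBN then NaOH/H2O2 adds H and B from the face anti to the angular methyl and gives ent-drimenol F2. Dess–Martin oxidation gives ent-drimenal F3. Salt-free Ph3P=CH2 at −78 → 0 °C methylenates F3, and the route is rejoined at 8.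

**Further compounds**
F1 | step 5 | (4aR,8aR)-2,5,5,8a-tetramethyl-1-methylidene-1,4,4a,5,6,7,8,8a-octahydronaphthalene | C=C1C(C)=CC[C@@H]2C(C)(C)CCC[C@@]12C
F2 | step 5 | ent-drimenol, [(1R,4aR,8aR)-2,5,5,8a-tetramethyl-1,4,4a,5,6,7,8,8a-octahydronaphthalen-1-yl]methanol | OC[C@@H]1C(C)=CC[C@@H]2C(C)(C)CCC[C@@]12C
F3 | step 5 | ent-drimenal, (1R,4aR,8aR)-2,5,5,8a-tetramethyl-1,4,4a,5,6,7,8,8a-octahydronaphthalene-1-carbaldehyde | O=C[C@@H]1C(C)=CC[C@@H]2C(C)(C)CCC[C@@]12C
F4 | step 8 | C7–C8 epoxide of 13 (oxirane oxygen anti to the angular methyl) | COC(=O)/C=C(\CC[C@@H]1[C@@]3(C)O[C@H]3C[C@@H]2C(C)(C)CCC[C@@]12C)COC(C)=O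
F5 | step 8 | C7 allylic alcohol of 13 with exocyclic C8=CH2 (OH anti to the angular methyl) | COC(=O)/C=C(\CC[C@@H]1C(=C)[C@@H](O)C[C@@H]2C(C)(C)CCC[C@@]12C)COC(C)=O
F6 | step 8 | primary allylic chloride (ClCH2 on C8, C7=C8 alkene) | COC(=O)/C=C(\CC[C@@H]1C(CCl)=CC[C@@H]2C(C)(C)CCC[C@@]12C)COC(C)=O
F7 | step 9 | C6–C7 epoxide of silyl dienol ether 15 (oxirane oxygen anti to the angular methyl) | COC(=O)/C=C(\CC[C@@H]1/C(=C\O[Si](C)(C)C(C)(C)C)[C@H]3O[C@H]3[C@@H]2C(C)(C)CCC[C@@]12C)COC(C)=O
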